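- Whatever the feed and the catalyst do, Sub and Sub2 meet the same Rea and the same Ctl at each instant. While neither turns into the other, they run on one clock at fixed relative speeds.

in all of them: Oth 0.14 mM
- Thursday's: Sub 0.14 M; Sub2 0.14 M; Rea 0.42 M (fed, over 80 min); Ctl 0.094 mM; run made earlier
- Saturday's: Sub 0.14 M; Sub2 0.14 M; Rea 0.42 M (fed, over 80 min); Ctl 0.21 mM; run made earlier
- Monday's: Sub 0.070 M; Sub2 0.070 M; Rea 0.42 M (fed, over 80 min); Ctl 0.14 mM; run made earlier
- flask: Sub 0.14 M; Sub2 0.14 M; Rea 0.420 M (fed, over 80 min); Ctl 0.14 mM; time 1.5 h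

| run | time / min | Prd / % | Prd2 / % |
|---|---|---|---|
| Thursday's | 15.0 | 1.7 | 0.5 |
| Thursday's | 30.0 | 4.6 | 2.9 |
| Thursday's | 40.0 | 7.0 | 4.5 |
| Thursday's | 60.0 | 13.7 | 9.0 |
| Thursday's | 80.0 | 19.1 | 13.4 |
| Saturday's | 6.00 | 0.4 | 0 |
| Saturday's | 10.0 | 0.4 | 0.2 |
| Saturday's | 20.0 | 5.3 | 3.1 |
| Saturday's | 40.0 | 13.6 | 9.1 |
| Saturday's | 80.0 | 31.0 | 23.1 |
| Monday's | 15.0 | 1.7 | 1.4 |
| Monday's | 30.0 | 7.4 | 5.0 |
| Monday's | 40.0 | 11.7 | 6.7 |
| Monday's | 60.0 | 20.6 | 13.2 |
| Monday's | 80.0 | 28.3 | 19.4 |

(standard deviation of a reading: 0.5 percentage points)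

- Ctl is single-handed; Sub and Sub2 are mirror images of each other, charged as a racemate, each of them at the stated concentration
- what may be going on: Rea + Oth -> Ctl2 + Zed; Sub + Ctl2 <-> Sub2 + Ctl2; Rea + Ctl + Sub -> Ctl + Prd; Ctl <-> Imd; Rea + Ctl + Sub2 -> Ctl + Prd2
- an excess is the difference of the two amounts in percent of their sum
- an excess is below zero if the other one leads

1. Prd and Prd2 together, in percent of the Sub and Sub2 charged together, at 1.5 h
2. excess of Prd over Prd2 in the product at 1.5 h
3. whether the exchange between Sub and Sub2 keeps pace with the reaction: how far the product's excess at 1.5 h gets from its value without exchange to its value with instant exchange (above 80% keeps pace, below 20% hardly takes part, else lags behind)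

- Work in logarithms of the fraction of each enantiomer's own charge left. Sub is half of the racemate, so Thursday's last readings leave 0.618 of Sub and 0.732 of Sub2.
- At the end of the feed, ln(fraction of Sub left) over ln(fraction of Sub2 left) reads 1.54 on Thursday's run, 1.56 on Saturday's and 1.70 on Monday's. Their mean 1.60 is my reading of the selectivity factor, the fixed ratio of the two log-survivals. Take −ln(fraction of Sub2 left) as your clock.
- First instants: at 10.0 min Saturday's run has received 0.125 of its Rea and shows 0.4% Prd, so the clock has barely started.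
- Middle: Thursday's clock goes from 0.0943 at 40.0 min to 0.312 at 80.0 min, while the feed runs.
- Meanwhile Sub falls faster, so the product's excess shrinks: Saturday's goes from 19.8% to 14.6%. Instant exchange would hold it at (factor − one)/(factor + one) = 23.1%, and the last reading stands well below that, so I expect exchange to hardly take part.
- End: scaling the Thursday and Saturday clocks by Ctl gives the flask 0.439 at the end of the feed.
- Rea's charge is 1.50 times the Sub and Sub2 together, so I let the clock keep Thursday's last pace, scaled by Ctl, for the remaining 10.0 min, reaching 0.523.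
- My reckoning for the flask then leaves 0.592 of Sub2 and 0.432 of Sub, which gives 48.8% product at an excess of 16.4%.
- The forecast says 48.5% (45% to 52%), 16.5% (14.5% to 19.5%) and "hardly takes part", on the ground “matching simple kinetic resolution, so exchange is negligible”.
- The flask gives 48.9% at an excess of 16.7%: exchange hardly takes part, getting 2.8% of the way.

    Rea + Oth → Ctl2 + Zed (k = 1.60 × 10⁻⁴ /M/s)
    Sub + Ctl2 ⇌ Sub2 + Ctl2, rate k2*[Ctl2]*[Sub] forward; the back reaction follows from the equilibrium constant (k = 1.20 /M/s)
    Rea + Ctl + Sub → Ctl + Prd (k = 9.80 /M²/s)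
    Ctl ⇌ Imd (K = 1.20, k = 1.70 × 10⁻⁴ /s)
    Rea + Ctl + Sub2 → Ctl + Prd2 (k = 6.10 /M²/s)

- In this flask, exchange moved a net 0.277% of the charge from Sub2 to Sub, and 59% of Sub2 left, raised to the power 1.60, gives 43.0% of Sub against the 44% the flask holds. The neighbouring flask, charged with 0.25 M of Rea, reaches 32.5% product at an excess of 19.2%. Its 73% of Sub2 left, raised to the same power, gives 61.1% of Sub, and that neighbouring flask holds 61%.

(Readings and results were generated by integration on assumed constants; scatter was added.)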